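**Strategy**

Everything rests on closing ring B last, at the C4–C4a bond (tetralin numbering: C1 carries ring C, C2 the sulfated arm, C3 the hydroxymethyl arm). The feature exploited is that C4 is an unsubstituted benzylic CH2 lying between ring A carbon C4a and C3, which bears a carboxyl-level arm. C4 can therefore be the CH2 terminus of an acrylate that a C4a aryl radical attacks in the 6-endo sense. One operation forms C4–C4a, closes ring B and creates C3. The precursor is an acyclic tert-butyl α-methylene ester with C1 and C2 already set and ring A brominated at C4a.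

Key step: step 10

Remark on the chemistry: the target is drawn as the free hydrogen sulfate. The sulfate is carried as its sodium salt and protonated only in the last operation, and the free acid should be kept cold.

Remark on numbering: cyclised compounds are named with the tetralin numbering above (ring A = C4a to C8a, OMe on C6, oxygen on C7).

**Route**

Step 1
Reactants: 1 2-bromo-5-hydroxy-4-methoxybenzaldehyde
Product: 2 5-(benzyloxy)-2-bromo-4-methoxybenzaldehyde
Conditions: BnBr, K2CO3, DMF, rt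
Reagents that add atoms: benzyl bromide, BrCc1ccccc1
Why: Williamson etherification of the phenoxide protects the future C7 oxygen as a benzyl ether and leaves the bromine para to it, on the carbon that becomes C4a.

Step 2
Reactants: 2 5-(benzyloxy)-2-bromo-4-methoxybenzaldehyde
Product: 3 methyl (E)-3-[5-(benzyloxy)-2-bromo-4-methoxyphenyl]prop-2-enoate
Conditions: Ph3P=CHCO2Me, PhMe, 80 °C
Reagents that add atoms: methyl (triphenylphosphoranylidene)acetate, COC(=O)C=P(c1ccccc1)(c1ccccc1)c1ccccc1
Why: Wittig olefination with a stabilised ylide should give the (E)-enoate, whose defined geometry is needed for face selection in step 3.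

Step 3
Reactants: 3 methyl (E)-3-[5-(benzyloxy)-2-bromo-4-methoxyphenyl]prop-2-enoate; 4 [4-(benzyloxy)-3-methoxyphenyl]boronic acid
Product: 5 methyl (3S)-3-[5-(benzyloxy)-2-bromo-4-methoxyphenyl]-3-[4-(benzyloxy)-3-methoxyphenyl]propanoate
Conditions: [RhCl(C2H4)2]2 (cat.), (R,R)-Ph-bod* [(1R,4R)-2,5-diphenylbicyclo[2.2.2]octa-2,5-diene] (cat.), KOH (0.2 equiv), 1,4-dioxane/H2O, 40 °C
Reagents that add atoms: none
Why: In this rhodium-catalysed asymmetric conjugate arylation (Hayashi–Miyaura reaction) the aryl–rhodium species adds across the enoate and water protonates the rhodium enolate; the chiral diene is expected to deliver ring C to the re face of C3 of the enoate (the α-re sense this ligand shows with enones, to be confirmed on the first run, the (S,S) ligand being the remedy), which sets C1 as S, the ethylene precatalyst leaves no achiral diene on rhodium, and the aryl bromide should be inert to univalent rhodium.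

Step 4
Reactants: 5 methyl (3S)-3,3-diarylpropanoate
Product: 7 (3S)-3-[5-(benzyloxy)-2-bromo-4-methoxyphenyl]-3-[4-(benzyloxy)-3-methoxyphenyl]propanoic acid, via lithium carboxylate 6 (not isolated)
Conditions: LiOH, THF/MeOH/H2O, rt; then HCl aq
Reagents that add atoms: lithium hydroxide, [Li+].[OH-]
Why: Plain ester saponification is safe here because C1 is β to the carboxyl group and cannot epimerise through the enolate.

Step 5
Reactants: 7 (3S)-3,3-diarylpropanoic acid; 8 (4S)-4-benzyl-1,3-oxazolidin-2-one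
Product: 10 (4S)-4-benzyl-3-[(3S)-3,3-diarylpropanoyl]-1,3-oxazolidin-2-one, via mixed pivalic anhydride 9 (not isolated)
Conditions: t-BuCOCl, Et3N, THF, −20 °C; then LiCl, 8, rt
Reagents that add atoms: pivaloyl chloride, CC(C)(C)C(=O)Cl (its atoms stay in intermediate 9 only)
Why: N-acylation of the oxazolidinone through the mixed anhydride with LiCl/Et3N attaches the auxiliary without an alkyllithium, which would attack the aryl bromide.

Step 6
Reactants: 10 N-acyl oxazolidinone; 11 tert-butyl bromoacetate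
Product: 13 tert-butyl (3S,4S)-3-{[(4S)-4-benzyl-2-oxo-1,3-oxazolidin-3-yl]carbonyl}-4-[5-(benzyloxy)-2-bromo-4-methoxyphenyl]-4-[4-(benzyloxy)-3-methoxyphenyl]butanoate, via sodium Z-enolate 12 (not isolated)
Conditions: NaN(SiMe3)2, THF, −78 °C; then 11, −78 → −40 °C
Reagents that add atoms: NaN(SiMe3)2, C[Si](C)(C)[N-][Si](C)(C)C.[Na+] (sodium in intermediate 12 only)
Why: In this Evans alkylation the chelated Z-enolate is attacked by the bromoacetate on the face opposite to the benzyl group of the (S)-auxiliary, which sets the future C2 in the configuration required by the target (S in this imide, R after the later priority changes).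

Step 7
Reactants: 13 alkylated imide
Product: 14 tert-butyl (3S,4S)-4-[5-(benzyloxy)-2-bromo-4-methoxyphenyl]-4-[4-(benzyloxy)-3-methoxyphenyl]-3-(hydroxymethyl)butanoate
Conditions: LiBH4, MeOH (1 equiv), THF, 0 °C
Reagents that add atoms: none
Why: Reductive cleavage of the auxiliary with LiBH4 should reduce the imide carbonyl to the C2 CH2OH arm and leave the hindered tert-butyl ester, which also resists lactonisation at 0 °C.

Step 8
Reactants: 14 hydroxy ester
Product: 15 tert-butyl (3S,4S)-4-[5-(benzyloxy)-2-bromo-4-methoxyphenyl]-4-[4-(benzyloxy)-3-methoxyphenyl]-3-({[tri(propan-2-yl)silyl]oxy}methyl)butanoate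
Conditions: i-Pr3SiCl, imidazole, DMF, rt
Reagents that add atoms: chlorotri(propan-2-yl)silane, CC(C)[Si](Cl)(C(C)C)C(C)C
Why: Silylation of the primary alcohol; the bulky triisopropylsilyl group is chosen because it should not migrate to the neighbouring arm when that arm is an alkoxide in step 13, which would scramble the site of sulfation.

Step 9
Reactants: 15 silyl ether ester
Product: 19 tert-butyl (3R,4S)-4-[5-(benzyloxy)-2-bromo-4-methoxyphenyl]-4-[4-(benzyloxy)-3-methoxyphenyl]-2-methylidene-3-({[tri(propan-2-yl)silyl]oxy}methyl)butanoate, via lithium ester enolate 16 (not isolated), via Mannich base 17 (not isolated), via trimethylammonium iodide 18 (not isolated)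
Conditions: LiN(i-Pr)2, THF, −78 °C; CH2=NMe2+ I−, −78 → 0 °C; then MeI, MeOH, rt; then NaHCO3 aq, CH2Cl2, rt
Reagents that add atoms: N,N-dimethylmethyleneiminium iodide, C=[N+](C)C.[I-]; LiN(i-Pr)2, CC(C)[N-]C(C)C.[Li+] (lithium in intermediate 16 only); iodomethane, CI (methyl in intermediate 18 only)
Why: α-Methylenation by Mannich reaction of the ester enolate, N-methylation and E1cB elimination of trimethylamine installs the future C4 as the acrylate CH2, and the mild bicarbonate base should keep the double bond terminal and C2 intact.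

Step 10
Reactants: 19 α-methylene ester (precursor of the key step)
Product: 20 tert-butyl (1S,2R)-7-(benzyloxy)-1-[4-(benzyloxy)-3-methoxyphenyl]-6-methoxy-2-({[tri(propan-2-yl)silyl]oxy}methyl)-1,2,3,4-tetrahydronaphthalene-3-carboxylate (C3 epimers)
Conditions: Bu3SnH, AIBN (both by syringe pump), PhMe (0.01 M), 90 °C
Reagents that add atoms: none
Why: The tributyltin radical abstracts bromine to give the σ-aryl radical at C4a, which adds to the unsubstituted CH2 terminus of the acrylate (the future C4); the resulting tertiary, ester-stabilised C3 radical then takes a hydrogen atom from Bu3SnH and carries the chain. This is the known 6-endo cyclisation of aryl radicals onto α-substituted acrylates under tin hydride conditions. Ring B closes in the 6-endo-trig mode, because the 5-exo alternative would require attack at the fully substituted C3 and would give a primary radical, so sterics, polarity and radical stability all favour C4. C3 is created by hydrogen-atom transfer, probably anti to the C2 arm, but its configuration is not relied upon since step 11 corrects it; C1 and C2 are not touched. The step needs regiocontrol (ring A only, C4a only), which the position of the bromine secures, and it needs ring closure to outrun direct reduction of the aryl radical, 1,5-hydrogen shift from C2–H and reversible stannyl addition to the acrylate, which slow hydride addition at high dilution should secure.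

Step 11
Reactants: 20 cyclised ester (C3 epimers)
Product: 21 tert-butyl (1S,2R,3R)-7-(benzyloxy)-1-[4-(benzyloxy)-3-methoxyphenyl]-6-methoxy-2-({[tri(propan-2-yl)silyl]oxy}methyl)-1,2,3,4-tetrahydronaphthalene-3-carboxylate
Conditions: KOt-Bu (0.3 equiv), t-BuOH/THF, rt
Reagents that add atoms: none
Why: Reversible enolisation at C3 (base-mediated ester epimerisation) should funnel both epimers to the thermodynamically preferred all-equatorial isomer, with the ester trans to the C2 arm (R at C3), while C1 and C2 carry no hydrogen acidic enough to exchange.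

Step 12
Reactants: 21 trans ester
Product: 22 [(1S,2R,3R)-7-(benzyloxy)-1-[4-(benzyloxy)-3-methoxyphenyl]-6-methoxy-2-({[tri(propan-2-yl)silyl]oxy}methyl)-1,2,3,4-tetrahydronaphthalen-3-yl]methanol
Conditions: LiAlH4, THF, 0 °C → rt
Reagents that add atoms: none
Why: Hydride reduction of the ester gives the C3 CH2OH arm without enolisation, and the silyl and benzyl ethers are inert to LiAlH4.

Step 13
Reactants: 22 C3 arm alcohol
Product: 23 (1S,2R,3R)-7-(benzyloxy)-1-[4-(benzyloxy)-3-methoxyphenyl]-3-[(benzyloxy)methyl]-6-methoxy-2-({[tri(propan-2-yl)silyl]oxy}methyl)-1,2,3,4-tetrahydronaphthalene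
Conditions: NaH, BnBr, Bu4NI (cat.), THF/DMF, 0 °C → rt
Reagents that add atoms: benzyl bromide, BrCc1ccccc1
Why: Williamson benzylation masks the C3 arm with a group that leaves in the final hydrogenolysis together with the two phenol protecting groups.

Step 14
Reactants: 23 tribenzyl silyl ether
Product: 24 [(1S,2R,3R)-7-(benzyloxy)-1-[4-(benzyloxy)-3-methoxyphenyl]-3-[(benzyloxy)methyl]-6-methoxy-1,2,3,4-tetrahydronaphthalen-2-yl]methanol
Conditions: Bu4NF, THF, rt
Reagents that add atoms: none
Why: Fluoride-induced desilylation frees only the C2 arm hydroxyl, since every other oxygen is a benzyl or methyl ether.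

Step 15
Reactants: 24 C2 arm alcohol
Product: 26 sodium [(1S,2R,3R)-7-(benzyloxy)-1-[4-(benzyloxy)-3-methoxyphenyl]-3-[(benzyloxy)methyl]-6-methoxy-1,2,3,4-tetrahydronaphthalen-2-yl]methyl sulfate, via pyridinium sulfate 25 (not isolated)
Conditions: SO3·pyridine, pyridine, rt; then NaHCO3 aq
Reagents that add atoms: sulfur trioxide–pyridine complex, O=S(=O)=O.c1ccncc1; NaHCO3, [Na+].OC([O-])=O
Why: O-Sulfation of the single free primary alcohol with the SO3–amine complex is site-specific by design, and exchange to the sodium salt removes pyridine, which would inhibit the palladium catalyst of the last step.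

Step 16
Reactants: 26 sodium sulfate tribenzyl ether
Product: 28 [(1S,2R,3R)-7-hydroxy-1-(4-hydroxy-3-methoxyphenyl)-3-(hydroxymethyl)-6-methoxy-1,2,3,4-tetrahydronaphthalen-2-yl]methyl hydrogen sulfate, via sodium salt 27 (not isolated)
Conditions: H2 (1 atm), Pd/C, MeOH, rt; then HCl aq (1.0 equiv), 0 °C, n-BuOH extraction
Reagents that add atoms: none
Why: Catalytic hydrogenolysis should cleave the two aryl benzyl ethers and the alkyl benzyl ether while the sulfate monoester salt and the three stereocentres stay untouched, and cold stoichiometric acid then gives the hydrogen sulfate form of the target.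

**Compound list**

1 | 2-bromo-5-hydroxy-4-methoxybenzaldehyde | COc1cc(Br)c(C=O)cc1O | starting material
2 | 5-(benzyloxy)-2-bromo-4-methoxybenzaldehyde | COc1cc(Br)c(C=O)cc1OCc1ccccc1 | intermediate
3 | methyl (E)-3-[5-(benzyloxy)-2-bromo-4-methoxyphenyl]prop-2-enoate | COC(=O)/C=C/c1cc(OCc2ccccc2)c(OC)cc1Br | intermediate
4 | [4-(benzyloxy)-3-methoxyphenyl]boronic acid | COc1cc(B(O)O)ccc1OCc1ccccc1 | starting material
5 | methyl (3S)-3-[5-(benzyloxy)-2-bromo-4-methoxyphenyl]-3-[4-(benzyloxy)-3-methoxyphenyl]propanoate | COc1cc([C@@H](c2cc(OCc3ccccc3)c(OC)cc2Br)CC(=O)OC)ccc1OCc1ccccc1 | intermediate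
6 | lithium (3S)-3-[5-(benzyloxy)-2-bromo-4-methoxyphenyl]-3-[4-(benzyloxy)-3-methoxyphenyl]propanoate | COc1cc([C@@H](c2cc(OCc3ccccc3)c(OC)cc2Br)CC(=O)[O-])ccc1OCc1ccccc1.[Li+] | intermediate (not isolated)
7 | (3S)-3-[5-(benzyloxy)-2-bromo-4-methoxyphenyl]-3-[4-(benzyloxy)-3-methoxyphenyl]propanoic acid | COc1cc([C@@H](c2cc(OCc3ccccc3)c(OC)cc2Br)CC(=O)O)ccc1OCc1ccccc1 | intermediate
8 | (4S)-4-benzyl-1,3-oxazolidin-2-one | O=C1N[C@@H](Cc2ccccc2)CO1 | starting material
9 | (3S)-3-[5-(benzyloxy)-2-bromo-4-methoxyphenyl]-3-[4-(benzyloxy)-3-methoxyphenyl]propanoic 2,2-dimethylpropanoic anhydride | COc1cc([C@@H](c2cc(OCc3ccccc3)c(OC)cc2Br)CC(=O)OC(=O)C(C)(C)C)ccc1OCc1ccccc1 | intermediate (not isolated)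
10 | (4S)-4-benzyl-3-{(3S)-3-[5-(benzyloxy)-2-bromo-4-methoxyphenyl]-3-[4-(benzyloxy)-3-methoxyphenyl]propanoyl}-1,3-oxazolidin-2-one | COc1cc([C@@H](c2cc(OCc3ccccc3)c(OC)cc2Br)CC(=O)N2[C@@H](Cc3ccccc3)COC2=O)ccc1OCc1ccccc1 | intermediate
11 | tert-butyl bromoacetate | CC(C)(C)OC(=O)CBr | starting material
12 | sodium (Z)-enolate of imide 10 (enolate double bond between the acyl carbon and its α-carbon, oxygen cis to the diarylmethyl group) | COc1cc([C@@H](c2cc(OCc3ccccc3)c(OC)cc2Br)/C=C(\[O-])N2[C@@H](Cc3ccccc3)COC2=O)ccc1OCc1ccccc1.[Na+] | intermediate (not isolated)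
13 | tert-butyl (3S,4S)-3-{[(4S)-4-benzyl-2-oxo-1,3-oxazolidin-3-yl]carbonyl}-4-[5-(benzyloxy)-2-bromo-4-methoxyphenyl]-4-[4-(benzyloxy)-3-methoxyphenyl]butanoate | COc1cc([C@@H](c2cc(OCc3ccccc3)c(OC)cc2Br)[C@@H](C(=O)N2[C@@H](Cc3ccccc3)COC2=O)CC(=O)OC(C)(C)C)ccc1OCc1ccccc1 | intermediate
14 | tert-butyl (3S,4S)-4-[5-(benzyloxy)-2-bromo-4-methoxyphenyl]-4-[4-(benzyloxy)-3-methoxyphenyl]-3-(hydroxymethyl)butanoate | COc1cc([C@@H](c2cc(OCc3ccccc3)c(OC)cc2Br)[C@@H](CO)CC(=O)OC(C)(C)C)ccc1OCc1ccccc1 | intermediate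
15 | tert-butyl (3S,4S)-4-[5-(benzyloxy)-2-bromo-4-methoxyphenyl]-4-[4-(benzyloxy)-3-methoxyphenyl]-3-({[tri(propan-2-yl)silyl]oxy}methyl)butanoate | COc1cc([C@@H](c2cc(OCc3ccccc3)c(OC)cc2Br)[C@@H](CO[Si](C(C)C)(C(C)C)C(C)C)CC(=O)OC(C)(C)C)ccc1OCc1ccccc1 | intermediate
16 | lithium enolate of ester 15 (enolate geometry not defined) | COc1cc([C@@H](c2cc(OCc3ccccc3)c(OC)cc2Br)[C@@H](CO[Si](C(C)C)(C(C)C)C(C)C)C=C([O-])OC(C)(C)C)ccc1OCc1ccccc1.[Li+] | intermediate (not isolated)
17 | tert-butyl (3R,4S)-4-[5-(benzyloxy)-2-bromo-4-methoxyphenyl]-4-[4-(benzyloxy)-3-methoxyphenyl]-2-[(dimethylamino)methyl]-3-({[tri(propan-2-yl)silyl]oxy}methyl)butanoate (both C2 epimers) | COc1cc([C@@H](c2cc(OCc3ccccc3)c(OC)cc2Br)[C@@H](CO[Si](C(C)C)(C(C)C)C(C)C)C(CN(C)C)C(=O)OC(C)(C)C)ccc1OCc1ccccc1 | intermediate (not isolated)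
18 | N,N,N-trimethylammonium iodide formed from 17 by N-methylation (both C2 epimers) | COc1cc([C@@H](c2cc(OCc3ccccc3)c(OC)cc2Br)[C@@H](CO[Si](C(C)C)(C(C)C)C(C)C)C(C[N+](C)(C)C)C(=O)OC(C)(C)C)ccc1OCc1ccccc1.[I-] | intermediate (not isolated)
19 | tert-butyl (3R,4S)-4-[5-(benzyloxy)-2-bromo-4-methoxyphenyl]-4-[4-(benzyloxy)-3-methoxyphenyl]-2-methylidene-3-({[tri(propan-2-yl)silyl]oxy}methyl)butanoate | COc1cc([C@@H](c2cc(OCc3ccccc3)c(OC)cc2Br)[C@@H](CO[Si](C(C)C)(C(C)C)C(C)C)C(=C)C(=O)OC(C)(C)C)ccc1OCc1ccccc1 | intermediate (precursor of the key step)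
20 | tert-butyl (1S,2R)-7-(benzyloxy)-1-[4-(benzyloxy)-3-methoxyphenyl]-6-methoxy-2-({[tri(propan-2-yl)silyl]oxy}methyl)-1,2,3,4-tetrahydronaphthalene-3-carboxylate, C3 epimers | COc1cc([C@H]2c3cc(OCc4ccccc4)c(OC)cc3CC(C(=O)OC(C)(C)C)[C@@H]2CO[Si](C(C)C)(C(C)C)C(C)C)ccc1OCc1ccccc1 | intermediate (product of the key step)
21 | tert-butyl (1S,2R,3R)-7-(benzyloxy)-1-[4-(benzyloxy)-3-methoxyphenyl]-6-methoxy-2-({[tri(propan-2-yl)silyl]oxy}methyl)-1,2,3,4-tetrahydronaphthalene-3-carboxylate (1,2-trans, 2,3-trans) | COc1cc([C@H]2c3cc(OCc4ccccc4)c(OC)cc3C[C@@H](C(=O)OC(C)(C)C)[C@@H]2CO[Si](C(C)C)(C(C)C)C(C)C)ccc1OCc1ccccc1 | intermediate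
22 | [(1S,2R,3R)-7-(benzyloxy)-1-[4-(benzyloxy)-3-methoxyphenyl]-6-methoxy-2-({[tri(propan-2-yl)silyl]oxy}methyl)-1,2,3,4-tetrahydronaphthalen-3-yl]methanol | COc1cc([C@H]2c3cc(OCc4ccccc4)c(OC)cc3C[C@@H](CO)[C@@H]2CO[Si](C(C)C)(C(C)C)C(C)C)ccc1OCc1ccccc1 | intermediate
23 | (1S,2R,3R)-7-(benzyloxy)-1-[4-(benzyloxy)-3-methoxyphenyl]-3-[(benzyloxy)methyl]-6-methoxy-2-({[tri(propan-2-yl)silyl]oxy}methyl)-1,2,3,4-tetrahydronaphthalene | COc1cc([C@H]2c3cc(OCc4ccccc4)c(OC)cc3C[C@@H](COCc3ccccc3)[C@@H]2CO[Si](C(C)C)(C(C)C)C(C)C)ccc1OCc1ccccc1 | intermediate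
24 | [(1S,2R,3R)-7-(benzyloxy)-1-[4-(benzyloxy)-3-methoxyphenyl]-3-[(benzyloxy)methyl]-6-methoxy-1,2,3,4-tetrahydronaphthalen-2-yl]methanol | COc1cc([C@H]2c3cc(OCc4ccccc4)c(OC)cc3C[C@@H](COCc3ccccc3)[C@@H]2CO)ccc1OCc1ccccc1 | intermediate
25 | pyridinium [(1S,2R,3R)-7-(benzyloxy)-1-[4-(benzyloxy)-3-methoxyphenyl]-3-[(benzyloxy)methyl]-6-methoxy-1,2,3,4-tetrahydronaphthalen-2-yl]methyl sulfate | COc1cc([C@H]2c3cc(OCc4ccccc4)c(OC)cc3C[C@@H](COCc3ccccc3)[C@@H]2COS(=O)(=O)[O-])ccc1OCc1ccccc1.c1cc[nH+]cc1 | intermediate (not isolated)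
26 | sodium [(1S,2R,3R)-7-(benzyloxy)-1-[4-(benzyloxy)-3-methoxyphenyl]-3-[(benzyloxy)methyl]-6-methoxy-1,2,3,4-tetrahydronaphthalen-2-yl]methyl sulfate | COc1cc([C@H]2c3cc(OCc4ccccc4)c(OC)cc3C[C@@H](COCc3ccccc3)[C@@H]2COS(=O)(=O)[O-])ccc1OCc1ccccc1.[Na+] | intermediate
27 | sodium [(1S,2R,3R)-7-hydroxy-1-(4-hydroxy-3-methoxyphenyl)-3-(hydroxymethyl)-6-methoxy-1,2,3,4-tetrahydronaphthalen-2-yl]methyl sulfate | COc1cc([C@H]2c3cc(O)c(OC)cc3C[C@@H](CO)[C@@H]2COS(=O)(=O)[O-])ccc1O.[Na+] | intermediate (not isolated)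
28 | [(1S,2R,3R)-7-hydroxy-1-(4-hydroxy-3-methoxyphenyl)-3-(hydroxymethyl)-6-methoxy-1,2,3,4-tetrahydronaphthalen-2-yl]methyl hydrogen sulfate | COc1cc([C@H]2c3cc(O)c(OC)cc3C[C@@H](CO)[C@@H]2COS(=O)(=O)O)ccc1O | target

**Step count and risks**

Total step count: 16. Longest linear sequence: 16 steps (1 to 28); compounds 4, 8 and 11 are bought.

The three steps most likely to fail:

1. Step 10 (radical ring closure). The aryl radical may be quenched before it cyclises, may take the C2 hydrogen by 1,5-shift, or the tin radical may add to the acrylate faster than it abstracts bromine. The fallback replaces the radical by a carbanion and sets out from 19. Bromine–lithium exchange (n-BuLi, THF, −100 °C) should give the C4a aryllithium F1. This would add intramolecularly to the CH2 terminus of the tert-butyl acrylate (Parham-type anionic conjugate addition; the tert-butyl ester resists direct attack) to give the cyclised lithium ester enolate F2. Protonation with NH4Cl returns to the route at 20, which is equilibrated in step 11 as before.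

2. Step 3 (asymmetric arylation). The ortho bromine may slow insertion or erode face selectivity, and the electron-rich boronic acid may protodeboronate. The fallback sets C1 with an auxiliary instead of a catalyst and sets out from 3. Saponification (LiOH) gives the cinnamic acid F3. Activation as the mixed pivalic anhydride F4 (t-BuCOCl, Et3N) and acylation of (R)-4-phenyl-1,3-oxazolidin-2-one (LiCl) give the enoyl imide F5. The aryl Grignard reagent F6, made from commercial 1-(benzyloxy)-4-bromo-2-methoxybenzene and Mg, is added with CuBr·SMe2 (THF, −40 °C) to give the conjugate adduct F7. The aryl group should enter anti to the phenyl group of the chelated s-cis imide, which corresponds to S at C1. Cleavage with LiOH/H2O2 returns to the route at acid 7.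

3. Step 9 (α-methylenation). Trapping of the hindered enolate by the iminium salt may be incomplete, or base may move the new double bond into conjugation with C2 and destroy that centre. The fallback is a deformylative methylenation and sets out from 15. The enolate (LiN(i-Pr)2, THF, −78 °C) is C-formylated with ethyl formate to the α-formyl ester F8. Aqueous formaldehyde with K2CO3 in THF should then give the aldol adduct, which loses formate to form the α-methylene ester directly, returning to the route at 19.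

**Further compounds**

F1 | step 10 | C4a aryllithium derived from 19 (lithium in place of bromine) | COc1cc([C@@H](c2cc(OCc3ccccc3)c(OC)cc2[Li])[C@@H](CO[Si](C(C)C)(C(C)C)C(C)C)C(=C)C(=O)OC(C)(C)C)ccc1OCc1ccccc1
F2 | step 10 | lithium ester enolate of cyclised ester 20 | COc1cc([C@H]2c3cc(OCc4ccccc4)c(OC)cc3CC(=C([O-])OC(C)(C)C)[C@@H]2CO[Si](C(C)C)(C(C)C)C(C)C)ccc1OCc1ccccc1.[Li+]
F3 | step 3 | (E)-3-[5-(benzyloxy)-2-bromo-4-methoxyphenyl]prop-2-enoic acid | OC(=O)/C=C/c1cc(OCc2ccccc2)c(OC)cc1Br
F4 | step 3 | (E)-3-[5-(benzyloxy)-2-bromo-4-methoxyphenyl]prop-2-enoic 2,2-dimethylpropanoic anhydride | CC(C)(C)C(=O)OC(=O)/C=C/c1cc(OCc2ccccc2)c(OC)cc1Br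
F5 | step 3 | (4R)-3-{(E)-3-[5-(benzyloxy)-2-bromo-4-methoxyphenyl]prop-2-enoyl}-4-phenyl-1,3-oxazolidin-2-one | O=C(/C=C/c1cc(OCc2ccccc2)c(OC)cc1Br)N1[C@H](c2ccccc2)COC1=O
F6 | step 3 | [4-(benzyloxy)-3-methoxyphenyl]magnesium bromide | COc1cc([Mg]Br)ccc1OCc1ccccc1
F7 | step 3 | (4R)-3-{(3S)-3-[5-(benzyloxy)-2-bromo-4-methoxyphenyl]-3-[4-(benzyloxy)-3-methoxyphenyl]propanoyl}-4-phenyl-1,3-oxazolidin-2-one | COc1cc([C@@H](c2cc(OCc3ccccc3)c(OC)cc2Br)CC(=O)N2[C@H](c3ccccc3)COC2=O)ccc1OCc1ccccc1
F8 | step 9 | tert-butyl (3R,4S)-4-[5-(benzyloxy)-2-bromo-4-methoxyphenyl]-4-[4-(benzyloxy)-3-methoxyphenyl]-2-formyl-3-({[tri(propan-2-yl)silyl]oxy}methyl)butanoate (C2 epimers, partly enolised) | COc1cc([C@@H](c2cc(OCc3ccccc3)c(OC)cc2Br)[C@@H](CO[Si](C(C)C)(C(C)C)C(C)C)C(C=O)C(=O)OC(C)(C)C)ccc1OCc1ccccc1
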